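The millimolar of nucleophile was the unit I counted in, for ash, which is the asked flask followed so far.

| flask | electrophile | nucleophile | remark | time |
|---|---|---|---|---|
| ash | 20 mM | 16 mM | the very flask that is asked about, followed so far |  |
| cedar | 13 mM | 16 mM | run made earlier |  |
| flask | 20 mM | 16.0 mM |  | 2.5 d |

- ash (time / h: electrophile / %, target / %): 2.50: 84, 9; 5.00: 80, 10; 8.00: 68, 6; 10.0: 68, 7; 12.0: 65, 4; 15.0: 61, 3; 20.0: 55, 1
- cedar (time / h: electrophile / %, target / %): 1.33: 92, 3; 4.00: 82, 10; 6.00: 77, 6; 10.0: 65, 6; 15.0: 57, 8; 20.0: 49, 5; 25.0: 42, 2

(each reading ± 2 percentage points)

- the analysis behind the earlier runs scatters by 2 percentage points, standard deviation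
- the earlier runs do not show how much of nucleophile is bound; that part of a forecast is a guess

* part of the electrophile that has reacted at 2.5 d
* share of the unused nucleophile that is free and not bound as protonated nucleophile, at 2.5 d

I supposed that each attack on the electrophile frees acid, and that this acid can hold a second nucleophile as protonated nucleophile, so one attack costs two. I therefore defined the nucleophile ceiling as the attacks that the charge pays for at that price, half the nucleophile charge: 8.00 mM. This is less than the electrophile charge of 20 mM, which made nucleophile the limiting reagent in ash.

Yet ash had lost 9.00 mM of electrophile by 20.0 h, more than the ceiling, and was still falling. These numbers conflict if one attack removes one electrophile. Target had faded to 1%, so I supposed that some target takes a second electrophile. Taken at the ceiling, that supposition gave 1.12 electrophile per attack in ash, a figure that carries the scatter of the reading. I committed to a stall a little past that loss, with the unused nucleophile standing mainly as protonated nucleophile, which is a guess: the runs do not show binding.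

The forecast gave 64% and 75%, holding that “binding is only partial”. The flask gave 53.7% and 6.23%.

    electrophile + nucleophile → acid set free + target (k = 3.50 M⁻¹ h⁻¹)
    nucleophile + acid set free ⇌ protonated nucleophile, settled at all times (K = 13000 M⁻¹)
    target → over-reaction product A (k = 0.200 h⁻¹)
    target → over-reaction product B (k = 5.60 × 10⁻⁵ h⁻¹)
    electrophile + target → side product (k = 6.10 M⁻¹ h⁻¹)

At 2.50 d the flask held 7.18 mM of protonated nucleophile, and its nucleophile balance gives 8.34 mM of attacks, close to the ceiling. Side product in the flask stood at 24.0%, a percentage in which each unit counts as two. A neighbouring flask with the same nucleophile charge, and so the same ceiling, had 5.0 mM of electrophile, which is below that ceiling. Its balance gives 4.18 mM of attacks, and 89.0% of its electrophile reacted, while 65.0% of its unused nucleophile stayed free.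

The runs stem from a simulated flask for an exercise, noise included.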